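The six-membered lactone (O1, C2 carbonyl, C3, C4, C5, C6) is traced back to an acyclic 1,3,5-triol. Everything rests on one disconnection at C6, the fully substituted O-bearing ring carbon whose methyl and C7 chain are sterically almost alike. A single palladium-catalysed conjunctive coupling joins the C7–C18 alkyl pinacol boronate, isopropenyllithium (C5, C6 and its methyl) and ethyl (E)-3-(triflyloxy)but-2-enoate (C2–C4 and the C4 methyl). It forms C6–C7 and C4–C5 and sets C6, because the methyl is on the alkenyl carbon from the start while C7 is delivered by a 1,2-shift from boron. The precursor is the open-chain lithium alkyl(isopropenyl)boronate; boron later becomes O1, and C4 is set by Sharpless epoxidation.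

Key step: step 5

Remark on numbering: atom labels such as C4, C6 or C7–C18 refer to the lactone (O1, C2 carbonyl, C4 carbinol, C6 ring carbon carrying the chain C7–C18); compound names carry their own locants.

Assumption: which antipode of the ferrocenyl bisphosphine leads to the (5S)-boronate is not taken as known. The (Rp,Rp) ligand is written as the working choice and would be replaced by its (Sp,Sp) antipode if correlation at alcohol 13 showed the opposite sense, with no other change to the route.

Step 1
Reactants: 1 undec-10-yn-1-ol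
Product: 2 11-bromoundec-1-yne
Conditions: CBr4, PPh3, CH2Cl2, 0 °C to rt
Reagents that add atoms: carbon tetrabromide, BrC(Br)(Br)Br
Why: Appel reaction, in which the alcohol is activated as an alkoxyphosphonium salt and bromide displaces Ph3P=O at the primary carbon by SN2, conditions under which a terminal alkyne is inert.

Step 2
Reactants: 2 11-bromoundec-1-yne, 3 benzyl bromide
Product: 5 [(2E)-12-bromododec-2-en-1-yl]benzene, via alkenylzirconocene chloride 4 (not isolated)
Conditions: Cp2Zr(H)Cl (1.3 equiv), THF, rt; then 3, Pd(PPh3)4 (5 mol%), THF, rt to 40 °C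
Reagents that add atoms: none
Why: Hydrozirconation followed by Negishi-type cross-coupling, in which syn addition of Zr–H places zirconium on the terminal carbon and fixes the (E) geometry, and the alkenyl group is then transferred with retention to the benzylpalladium bromide formed from 3 and zerovalent palladium, the unactivated primary C–Br bond being left alone by both reagents.

Step 3
Reactants: 5 [(2E)-12-bromododec-2-en-1-yl]benzene
Product: 6 4,4,5,5-tetramethyl-2-[(10E)-12-phenyldodec-10-en-1-yl]-1,3,2-dioxaborolane
Conditions: B2pin2 (1.5 equiv), CuI (10 mol%), PPh3 (13 mol%), LiOMe (2 equiv), DMF, rt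
Reagents that add atoms: bis(pinacolato)diboron, CC1(C)OB(OC1(C)C)B1OC(C)(C)C(C)(C)O1
Why: Copper-catalysed borylation of a primary alkyl bromide, in which a boryl–copper species made from B2pin2 and LiOMe replaces bromide, the weak methoxide base being unable to move the skipped alkene into conjugation with the arene.

Step 4
Reactants: 7 ethyl acetoacetate
Product: 8 ethyl (2E)-3-{[(trifluoromethyl)sulfonyl]oxy}but-2-enoate
Conditions: Tf2O (1.3 equiv), aq. Me4NOH, hexane, 5 °C to rt
Reagents that add atoms: trifluoromethanesulfonic anhydride, O=S(=O)(OS(=O)(=O)C(F)(F)F)C(F)(F)F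
Why: Enol triflate formation by O-sulfonylation of a β-keto ester enolate, the non-chelating tetramethylammonium counter-ion favouring the extended enolate with oxygen anti to the ester, so that the (E)-triflate should result.

Step 5
Reactants: 6 4,4,5,5-tetramethyl-2-[(10E)-12-phenyldodec-10-en-1-yl]-1,3,2-dioxaborolane, 9 2-bromopropene, 8 ethyl (2E)-3-{[(trifluoromethyl)sulfonyl]oxy}but-2-enoate
Product: 12 ethyl (2E,5S,15E)-3,5-dimethyl-17-phenyl-5-(4,4,5,5-tetramethyl-1,3,2-dioxaborolan-2-yl)heptadeca-2,15-dienoate, via isopropenyllithium 10 (not isolated), via lithium ate complex 11 (not isolated)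
Conditions: 9 (1.0 equiv), tBuLi (2.0 equiv), Et2O, −78 °C; then 6 (1.05 equiv), −78 °C to rt; solvent switch to THF, KOTf (2 equiv); Pd(OAc)2 (3 mol%), (Rp,Rp)-1,1'-bis[(S)-(dimethylamino)(phenyl)methyl]-2,2'-bis(diphenylphosphino)ferrocene (3.6 mol%), 8 (1.2 equiv), 60 °C
Reagents that add atoms: none
Why: Proposed new method: isopropenyllithium 10 adds to the boron of 6 to give the four-coordinate boronate 11, and the cationic alkenylpalladium triflate formed by oxidative addition of 8 to zerovalent palladium (metal trans to the ester) binds the electron-rich isopropenyl π bond and induces a 1,2-shift of the C7 alkyl group from boron to C6 anti to the metal (C6–C7); reductive elimination from the resulting divalent alkyl(alkenyl)palladium then joins C5 to C4 and returns the catalyst. The closest known reaction type is the palladium-catalysed enantioselective conjunctive cross-coupling of α-substituted alkenyl boron ate complexes with aryl and simple alkenyl triflates to give tertiary boronic esters; a β-triflyloxy enoate has not served as the electrophile, but such triflates add oxidatively with ease and the more electron-poor alkenylpalladium should be a stronger π acid, which favours the metallate shift. No ring is closed. The C6 stereocentre is controlled by the chiral ferrocenyl bisphosphine, which decides the face of the isopropenyl group that binds palladium, and methyl and chain are distinguished because the methyl is part of the alkene while the chain migrates. The step needs the metallate shift to win over direct transmetallation of the isopropenyl group and over uncatalysed addition–elimination at the enoate, and it needs the (E) geometry to survive; the non-coordinating triflate with bromide removed as KBr keeps palladium cationic, the absence of free organolithium spares the ester, and reductive elimination with retention at the sp2 carbon should carry the geometry of 8 into 12.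

Step 6
Reactants: 12 ethyl (2E,5S,15E)-3,5-dimethyl-17-phenyl-5-(4,4,5,5-tetramethyl-1,3,2-dioxaborolan-2-yl)heptadeca-2,15-dienoate
Product: 13 ethyl (2E,5R,15E)-5-hydroxy-3,5-dimethyl-17-phenylheptadeca-2,15-dienoate
Conditions: NaBO3·4H2O (5 equiv), THF/H2O, rt
Reagents that add atoms: sodium perborate tetrahydrate, [Na+].[O-]OB=O.O.O.O.O
Why: Oxidation of a carbon–boron bond, in which perborate adds to boron and the tertiary alkyl group migrates to oxygen with retention (the descriptor changes from S to R only because oxygen outranks carbon while boron does not), the weakly basic reagent leaving the enoate and its (E) geometry untouched.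

Step 7
Reactants: 13 ethyl (2E,5R,15E)-5-hydroxy-3,5-dimethyl-17-phenylheptadeca-2,15-dienoate
Product: 14 (2E,5R,15E)-3,5-dimethyl-17-phenylheptadeca-2,15-diene-1,5-diol
Conditions: iBu2AlH (3.5 equiv), CH2Cl2, −78 to 0 °C
Reagents that add atoms: none
Why: 1,2-Reduction of an α,β-unsaturated ester by iBu2AlH to the (E)-allylic alcohol, the tertiary hydroxyl being merely deprotonated and both alkenes inert.

Step 8
Reactants: 14 (2E,5R,15E)-3,5-dimethyl-17-phenylheptadeca-2,15-diene-1,5-diol
Product: 15 (2R,3R,5R,15E)-2,3-epoxy-3,5-dimethyl-17-phenylheptadec-15-ene-1,5-diol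
Conditions: Ti(OiPr)4 (20 mol%), D-(−)-diethyl tartrate (25 mol%), tBuOOH (2 equiv), 4 Å MS, CH2Cl2, −20 °C
Reagents that add atoms: tert-butyl hydroperoxide, CC(C)(C)OO
Why: Sharpless asymmetric epoxidation, in which the titanium tartrate catalyst binds the primary allylic alcohol and delivers oxygen to one face of the trisubstituted alkene, D-(−)-diethyl tartrate giving the (2R,3R)-epoxide as with other (E)-3-methylalk-2-en-1-ols, while the C15–C16 alkene, which has no allylic hydroxyl, is not epoxidised.

Step 9
Reactants: 15 (2R,3R,5R,15E)-2,3-epoxy-3,5-dimethyl-17-phenylheptadec-15-ene-1,5-diol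
Product: 16 (3S,5R,15E)-3,5-dimethyl-17-phenylheptadec-15-ene-1,3,5-triol
Conditions: NaAlH2(OCH2CH2OMe)2 (4 equiv), THF, 0 °C to rt
Reagents that add atoms: none
Why: Regioselective reductive opening of a 2,3-epoxy alcohol, in which the aluminate formed at the C1 oxygen delivers hydride intramolecularly to C2, so that the C3–O bond and its configuration are kept and the 1,3-diol should result (the descriptor at C3 becomes S only through a change in priorities).

Step 10
Reactants: 16 (3S,5R,15E)-3,5-dimethyl-17-phenylheptadec-15-ene-1,3,5-triol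
Product: 19 trisphaerolide A [(4R,6R)-4-hydroxy-4,6-dimethyl-6-[(10E)-12-phenyldodec-10-en-1-yl]oxan-2-one], via hydroxy aldehyde 17 (not isolated), via lactol 18 (not isolated)
Conditions: TEMPO (20 mol%), PhI(OAc)2 (2.5 equiv), CH2Cl2, rt
Reagents that add atoms: none
Why: Oxidative lactonisation, in which the oxoammonium salt derived from TEMPO oxidises only the primary alcohol, the aldehyde is trapped by the tertiary hydroxyl at C5 of the triol (C6 of the lactone) as the six-membered lactol, and a second oxidation gives the δ-lactone, the tertiary alcohols and the remote alkene being inert.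

Compound list
1 | undec-10-yn-1-ol | C#CCCCCCCCCCO | starting material
2 | 11-bromoundec-1-yne | C#CCCCCCCCCCBr | intermediate
3 | benzyl bromide | BrCc1ccccc1 | starting material
4 | [(1E)-11-bromoundec-1-en-1-yl]chlorobis(cyclopentadienyl)zirconium | BrCCCCCCCCC/C=C/[Zr](Cl)(C1C=CC=C1)C1C=CC=C1 | intermediate
5 | [(2E)-12-bromododec-2-en-1-yl]benzene | BrCCCCCCCCC/C=C/Cc1ccccc1 | intermediate
6 | 4,4,5,5-tetramethyl-2-[(10E)-12-phenyldodec-10-en-1-yl]-1,3,2-dioxaborolane | CC1(C)OB(CCCCCCCCC/C=C/Cc2ccccc2)OC1(C)C | intermediate
7 | ethyl acetoacetate | CCOC(=O)CC(C)=O | starting material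
8 | ethyl (2E)-3-{[(trifluoromethyl)sulfonyl]oxy}but-2-enoate | CCOC(=O)/C=C(\C)OS(=O)(=O)C(F)(F)F | intermediate
9 | 2-bromopropene | CC(Br)=C | starting material
10 | isopropenyllithium | [Li]C(C)=C | intermediate
11 | lithium isopropenyl[(10E)-12-phenyldodec-10-en-1-yl](pinacolato)borate | [Li+].CC(=C)[B-]1(CCCCCCCCC/C=C/Cc2ccccc2)OC(C)(C)C(C)(C)O1 | intermediate
12 | ethyl (2E,5S,15E)-3,5-dimethyl-17-phenyl-5-(4,4,5,5-tetramethyl-1,3,2-dioxaborolan-2-yl)heptadeca-2,15-dienoate | CCOC(=O)/C=C(\C)C[C@](C)(B1OC(C)(C)C(C)(C)O1)CCCCCCCCC/C=C/Cc1ccccc1 | intermediate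
13 | ethyl (2E,5R,15E)-5-hydroxy-3,5-dimethyl-17-phenylheptadeca-2,15-dienoate | CCOC(=O)/C=C(\C)C[C@](C)(O)CCCCCCCCC/C=C/Cc1ccccc1 | intermediate
14 | (2E,5R,15E)-3,5-dimethyl-17-phenylheptadeca-2,15-diene-1,5-diol | OC/C=C(\C)C[C@](C)(O)CCCCCCCCC/C=C/Cc1ccccc1 | intermediate
15 | (2R,3R,5R,15E)-2,3-epoxy-3,5-dimethyl-17-phenylheptadec-15-ene-1,5-diol | OC[C@H]1O[C@]1(C)C[C@](C)(O)CCCCCCCCC/C=C/Cc1ccccc1 | intermediate
16 | (3S,5R,15E)-3,5-dimethyl-17-phenylheptadec-15-ene-1,3,5-triol | OCC[C@](C)(O)C[C@](C)(O)CCCCCCCCC/C=C/Cc1ccccc1 | intermediate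
17 | (3R,5R,15E)-3,5-dihydroxy-3,5-dimethyl-17-phenylheptadec-15-enal | O=CC[C@](C)(O)C[C@](C)(O)CCCCCCCCC/C=C/Cc1ccccc1 | intermediate
18 | (4R,6R)-4,6-dimethyl-6-[(10E)-12-phenyldodec-10-en-1-yl]oxane-2,4-diol (both anomers) | OC1C[C@](C)(O)C[C@](C)(O1)CCCCCCCCC/C=C/Cc1ccccc1 | intermediate
19 | trisphaerolide A, (4R,6R)-4-hydroxy-4,6-dimethyl-6-[(10E)-12-phenyldodec-10-en-1-yl]oxan-2-one | C[C@]1(O)CC(=O)O[C@](C)(CCCCCCCCC/C=C/Cc2ccccc2)C1 | target

Total step count: 10. Longest linear sequence: 9 steps (steps 1, 2, 3, 5, 6, 7, 8, 9, 10); step 4 is a one-step side branch.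

Steps most likely to fail

First, step 5. The untested electron-poor triflate may divert the ate complex into direct transfer of the isopropenyl group to palladium, or into uncatalysed addition–elimination at the β-carbon of the enoate. The β-palladated enoate may also lose its geometry, which would later give the C4 epimer. The fallback lowers the oxidation level of the electrophile before the coupling, so that the coupling partner is a simple, non-conjugated alkenyl triflate of the class already established for this reaction. Setting out from 8, iBu2AlH (CH2Cl2, −78 °C) should reduce the ester to (E)-4-hydroxybut-2-en-2-yl trifluoromethanesulfonate F1. TBSCl and imidazole then give (E)-4-[(tert-butyldimethylsilyl)oxy]but-2-en-2-yl trifluoromethanesulfonate F2. F2 is coupled with ate complex 11 (made from 6 and 10 as in step 5) under the same Pd(OAc)2/bisphosphine catalyst to give tert-butyl{[(2E,5S,15E)-3,5-dimethyl-17-phenyl-5-(4,4,5,5-tetramethyl-1,3,2-dioxaborolan-2-yl)heptadeca-2,15-dien-1-yl]oxy}dimethylsilane F3. NaBO3·4H2O oxidises the C–B bond to give (2E,5R,15E)-1-{[tert-butyl(dimethyl)silyl]oxy}-3,5-dimethyl-17-phenylheptadeca-2,15-dien-5-ol F4, and Bu4NF removes the silyl group to give diol 14, where the route is rejoined.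

Second, step 10. The β-hydroxy aldehyde may undergo retro-aldol cleavage or dehydration, or the oxidation may stall at the lactol stage because the ring has to be closed by a tertiary hydroxyl. The fallback closes the ring by acyl substitution at the acid oxidation level instead of by oxidation of a lactol. Setting out from 16, TEMPO (cat.) and PhI(OAc)2 in MeCN/H2O should take the primary alcohol through the hydrated aldehyde to (3R,5R,15E)-3,5-dihydroxy-3,5-dimethyl-17-phenylheptadec-15-enoic acid F7. F7 is then lactonised under Yamaguchi conditions (2,4,6-trichlorobenzoyl chloride, Et3N, then DMAP, toluene) to give 19.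

Third, step 8. The free tertiary hydroxyl may compete with the allylic alcohol for titanium, which would slow turnover and erode facial selectivity. The fallback epoxidises before the C–B bond is oxidised, so that the allylic hydroxyl is the only one present. Setting out from 12, iBu2AlH gives (2E,5S,15E)-3,5-dimethyl-17-phenyl-5-(4,4,5,5-tetramethyl-1,3,2-dioxaborolan-2-yl)heptadeca-2,15-dien-1-ol F5. Sharpless epoxidation with the same Ti(OiPr)4/D-(−)-diethyl tartrate catalyst gives (2R,3R,5S,15E)-2,3-epoxy-3,5-dimethyl-17-phenyl-5-(4,4,5,5-tetramethyl-1,3,2-dioxaborolan-2-yl)heptadec-15-en-1-ol F6. NaBO3·4H2O then oxidises the C–B bond with retention to give epoxy diol 15, where the route is rejoined.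

Further compounds
F1 | step 5 | (E)-4-hydroxybut-2-en-2-yl trifluoromethanesulfonate | OC/C=C(\C)OS(=O)(=O)C(F)(F)F
F2 | step 5 | (E)-4-[(tert-butyldimethylsilyl)oxy]but-2-en-2-yl trifluoromethanesulfonate | CC(C)(C)[Si](C)(C)OC/C=C(\C)OS(=O)(=O)C(F)(F)F
F3 | step 5 | tert-butyl{[(2E,5S,15E)-3,5-dimethyl-17-phenyl-5-(4,4,5,5-tetramethyl-1,3,2-dioxaborolan-2-yl)heptadeca-2,15-dien-1-yl]oxy}dimethylsilane | CC(C)(C)[Si](C)(C)OC/C=C(\C)C[C@](C)(B1OC(C)(C)C(C)(C)O1)CCCCCCCCC/C=C/Cc1ccccc1
F4 | step 5 | (2E,5R,15E)-1-{[tert-butyl(dimethyl)silyl]oxy}-3,5-dimethyl-17-phenylheptadeca-2,15-dien-5-ol | CC(C)(C)[Si](C)(C)OC/C=C(\C)C[C@](C)(O)CCCCCCCCC/C=C/Cc1ccccc1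
F5 | step 8 | (2E,5S,15E)-3,5-dimethyl-17-phenyl-5-(4,4,5,5-tetramethyl-1,3,2-dioxaborolan-2-yl)heptadeca-2,15-dien-1-ol | OC/C=C(\C)C[C@](C)(B1OC(C)(C)C(C)(C)O1)CCCCCCCCC/C=C/Cc1ccccc1
F6 | step 8 | (2R,3R,5S,15E)-2,3-epoxy-3,5-dimethyl-17-phenyl-5-(4,4,5,5-tetramethyl-1,3,2-dioxaborolan-2-yl)heptadec-15-en-1-ol | OC[C@H]1O[C@]1(C)C[C@](C)(B2OC(C)(C)C(C)(C)O2)CCCCCCCCC/C=C/Cc1ccccc1
F7 | step 10 | (3R,5R,15E)-3,5-dihydroxy-3,5-dimethyl-17-phenylheptadec-15-enoic acid | OC(=O)C[C@](C)(O)C[C@](C)(O)CCCCCCCCC/C=C/Cc1ccccc1
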